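Target: (3R)-all-E-3',4',7,8,7',8'-hexadehydro-β,β-caroten-3-ol (carotenoid numbering; ring A = C1–C6 with C3–OH, ring B = C1'–C6' with the C3'=C4'–C5'=C6' diene). The hardest task is to join an unsymmetrical, labile chain with all seven C=C bonds E, although 9E/9'E next to the alkynes is not the thermodynamic geometry and would be put at risk in any allylic C11 ylide or anion.
Cuts: first C14–C15, C15'–C14' and the two bonds C13–CH3 and C13'–CH3 (key step: C18 + CH3 + C2 + CH3 + C18). Next C6–C7 and C6'–C7' (ring enol triflate + alkyne), then C11=C12 inside one chain module that serves both halves.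
Forward: the C7–C14 module is made once and clipped onto the ring A triflate and onto the ring B dienyl triflate. The two terminal alkynes are then methylaluminated and stitched in one flask, first to the iodine end and then to the bromine end of (E)-BrCH=CHI.
Enabling feature: the unsubstituted C15=C15' ethene lies between two identical (E)-C13(CH3)=C14H units, and each of these is the retron of a syn methylmetalation of a terminal alkyne. The alkynes C7≡C8 and C7'≡C8' are shielded by the fully substituted C6/C9 and C6'/C9', so the ring A/ring B difference can be carried by the I/Br difference of a C2 linchpin.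
Stereochemistry: C3 (R) comes from an ene-reductase/carbonyl-reductase cascade on ketoisophorone. 9E/9'E is bought with (E)-3-methylpent-2-en-4-yn-1-ol, 11E/11'E comes from the HWE step, 13E/13'E from syn addition, and 15E from the linchpin.

Key step: step 11

Remark: carotenoid numbering is used for all chain positions. From step 7 on, all polyenynes are assumed to be handled under argon and in dim light.

Step 1
Reactants: 1 ketoisophorone (2,6,6-trimethylcyclohex-2-ene-1,4-dione)
Product: 3 (4R,6R)-4-hydroxy-2,2,6-trimethylcyclohexanone (actinol), via (6R)-levodione 2 (not isolated)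
Conditions: ene-reductase (Old Yellow Enzyme family), then carbonyl reductase (short-chain dehydrogenase of the levodione-reductase type), NAD(P)+ cat., glucose dehydrogenase, D-glucose, phosphate buffer pH 7, 30 °C
Reagents that add atoms: none
Why: Asymmetric bioreduction cascade in which the flavin ene-reductase adds hydride and proton anti across the activated C=C and sets the methyl centre (R), after which the carbonyl reductase delivers hydride to one face of the unhindered C4 ketone only and sets C4 (R), the future C3 of the target, while the neopentyl ketone is not accepted.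

Step 2
Reactants: 3 actinol
Product: 4 (4R,6R)-4-(tert-butyldimethylsilyloxy)-2,2,6-trimethylcyclohexanone
Conditions: TBSCl, imidazole, DMF, rt
Reagents that add atoms: tert-butyldimethylsilyl chloride, CC(C)(C)[Si](C)(C)Cl
Why: Standard silyl ether formation removes the only acidic proton before the enolate, copper acetylide and organoaluminium steps and touches no stereocentre.

Step 3
Reactants: 4 TBS-actinol
Product: 5 (4R)-4-(tert-butyldimethylsilyloxy)-2,6,6-trimethylcyclohex-1-en-1-yl trifluoromethanesulfonate (ring A triflate)
Conditions: LDA, THF, −78 to 0 °C; PhNTf2, 0 °C to rt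
Reagents that add atoms: N-phenylbis(trifluoromethanesulfonimide), O=S(=O)(N(c1ccccc1)S(=O)(=O)C(F)(F)F)C(F)(F)F
Why: Enol triflate formation in which the ketone has a single α-hydrogen, so only the tetrasubstituted enolate (future C5=C6) can form and be O-sulfonylated; the methyl-bearing stereocentre is erased on purpose and the γ-placed OTBS group cannot β-eliminate.

Step 4
Reactants: 6 2,6,6-trimethylcyclohex-2-en-1-one
Product: 7 2,6,6-trimethylcyclohexa-1,3-dien-1-yl trifluoromethanesulfonate (ring B triflate)
Conditions: KHMDS, THF, −78 to 0 °C; PhNTf2, −78 °C to rt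
Reagents that add atoms: N-phenylbis(trifluoromethanesulfonimide), O=S(=O)(N(c1ccccc1)S(=O)(=O)C(F)(F)F)C(F)(F)F
Why: Vinylogous enol triflate formation in which, with no α'-hydrogen present, the non-reducing amide base can only remove the γ-hydrogen (future C3'), and O-sulfonylation of the linear dienolate gives the C3'=C4'–C5'=C6' diene of ring B directly.

Step 5
Reactants: 8 (E)-3-methylpent-2-en-4-yn-1-ol
Product: 9 (E)-3-methylpent-2-en-4-ynal
Conditions: activated MnO2, CH2Cl2, rt
Reagents that add atoms: none
Why: Allylic alcohol oxidation with MnO2 is neutral and heterogeneous, so the terminal alkyne survives and the purchased E geometry (future 9E/9'E) is kept.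

Step 6
Reactants: 10 3-bromo-1-(trimethylsilyl)prop-1-yne
Product: 11 diethyl [3-(trimethylsilyl)prop-2-yn-1-yl]phosphonate
Conditions: P(OEt)3, neat, 130 °C
Reagents that add atoms: triethyl phosphite, CCOP(OCC)OCC
Why: Michaelis–Arbuzov reaction of a primary propargylic bromide, with the C-silyl group blocking the acidic alkyne terminus.

Step 7
Reactants: 9 (E)-3-methylpent-2-en-4-ynal; 11 silylpropargyl phosphonate
Product: 12 trimethyl[(3E,5E)-6-methylocta-3,5-diene-1,7-diyn-1-yl]silane (chain module C7–C14, free alkyne at C7, TMS at C14)
Conditions: LiHMDS, THF, −78 to 0 °C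
Reagents that add atoms: none
Why: Horner–Wadsworth–Emmons olefination with a propargylic phosphonate is E-selective for the new C11=C12 bond, and because C9=C10 sits in the enal electrophile and not in an allyl anion its geometry is not put at risk.

Step 8
Reactants: 5 ring A triflate; 12 chain module
Product: 14 tert-butyldimethyl{[(1R)-3,5,5-trimethyl-4-[(3E,5E)-3-methylocta-3,5-diene-1,7-diyn-1-yl]cyclohex-3-en-1-yl]oxy}silane (C18 alkyne A), via C14-silylated dienediyne A 13 (not isolated)
Conditions: Pd(PPh3)4 cat., CuI cat., i-Pr2NH, DMF, rt to 45 °C; crude, then K2CO3 cat., MeOH–THF, rt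
Reagents that add atoms: none
Why: Sonogashira coupling forms C6–C7 at the only free terminal alkyne of 12 without touching any C=C geometry, and catalytic methanolysis then cleaves the alkynyl C–Si bond while the hindered secondary TBS ether stays.

Step 9
Reactants: 7 ring B triflate; 12 chain module
Product: 16 1-[(3E,5E)-3-methylocta-3,5-diene-1,7-diyn-1-yl]-2,6,6-trimethylcyclohexa-1,3-diene (C18 alkyne B), via C14'-silylated dienediyne B 15 (not isolated)
Conditions: Pd(PPh3)4 cat., CuI cat., i-Pr2NH, DMF, rt; crude, then K2CO3 cat., MeOH–THF, rt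
Reagents that add atoms: none
Why: Sonogashira coupling of the dienyl triflate forms C6'–C7' with the ring diene already in place, and methanolysis of the alkynylsilane frees the C14' terminus.

Step 10
Reactants: 17 acetylene
Product: 18 (E)-1-bromo-2-iodoethene
Conditions: IBr, aq. HBr, 0 °C
Reagents that add atoms: iodine monobromide, BrI
Why: Electrophilic anti addition of I–Br to acetylene through a bridged iodonium ion gives the E-dihalide with two C–X bonds of different strength.

Step 11
Reactants: 16 C18 alkyne B; 18 (E)-1-bromo-2-iodoethene; 14 C18 alkyne A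
Product: 22 (3R)-3-(tert-butyldimethylsilyloxy)-3',4',7,8,7',8'-hexadehydro-β,β-carotene (all-E), via alkenylalane B 19 (not isolated), via bromopolyene B 20 (not isolated), via alkenylalane A 21 (not isolated)
Conditions: (a) 16, Me3Al, Cp2ZrCl2 cat., ClCH2CH2Cl, 23 °C, evaporate volatiles, THF; (b) 18, Pd2(dba)3/P(2-furyl)3 cat., ZnCl2 cat., DMF, 0 to 23 °C; (c) alane from 14 made as in (a), 23 °C
Reagents that add atoms: trimethylaluminium, C[Al](C)C
Why: Zr-catalysed syn methylalumination of each terminal alkyne puts CH3 on the internal carbon (C13, C13') and aluminium on the terminal carbon (C14, C14'); Pd(0) then inserts first into the weaker C–I bond of 18, and transmetalation (Al to Zn to Pd) followed by reductive elimination with retention gives bromopolyene 20, whose C–Br bond enters a second cycle only when alane 21 is added. The closest known reaction type is Zr-catalysed carboalumination followed by Pd/Zn-catalysed alkenyl–alkenyl (Negishi-type) coupling with a 1-bromo-2-iodoethene linchpin, which has been applied to unsymmetrical polyenes of this length. No ring is closed and no stereocentre is formed; three C=C geometries are fixed, 13E and 13'E by the syn addition and 15E by retention of the E-linchpin. The step needs terminal-over-internal alkyne selectivity, which the substrate secures because C7≡C8 and C7'≡C8' are internal and flanked by the fully substituted C6/C9 and C6'/C9', and it needs I-before-Br order, which the bond-strength gap and the order of addition secure, so that ring B and ring A end up on opposite ends. C3, the TBS ether, the ring B diene and the 9E/9'E enyne bonds are spectators because no carbanion, ylide or protic acid is generated next to them. Four C–C bonds and the whole C40 skeleton arise from two C18 alkynes that differ only in the ring.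

Step 12
Reactants: 22 TBS-protected target
Product: 23 (3R)-all-E-3',4',7,8,7',8'-hexadehydro-β,β-caroten-3-ol (target)
Conditions: TBAF, AcOH (1:1), THF, 0 °C to rt
Reagents that add atoms: none
Why: Buffered fluoride-mediated desilylation breaks only the Si–O bond, so C3 keeps its configuration and base- or acid-induced isomerisation of the polyenyne is avoided.

Compound list
1 | ketoisophorone (2,6,6-trimethylcyclohex-2-ene-1,4-dione) | CC1=CC(=O)CC(C)(C)C1=O | starting material
2 | (6R)-levodione ((6R)-2,2,6-trimethylcyclohexane-1,4-dione) | O=C1[C@H](C)CC(=O)CC1(C)C | intermediate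
3 | (4R,6R)-4-hydroxy-2,2,6-trimethylcyclohexanone (actinol) | O=C1[C@H](C)C[C@@H](O)CC1(C)C | intermediate
4 | (4R,6R)-4-(tert-butyldimethylsilyloxy)-2,2,6-trimethylcyclohexanone | O=C1[C@H](C)C[C@@H](O[Si](C)(C)C(C)(C)C)CC1(C)C | intermediate
5 | ring A triflate, (4R)-4-(tert-butyldimethylsilyloxy)-2,6,6-trimethylcyclohex-1-en-1-yl triflate | O=S(=O)(OC1=C(C)C[C@@H](O[Si](C)(C)C(C)(C)C)CC1(C)C)C(F)(F)F | intermediate
6 | 2,6,6-trimethylcyclohex-2-en-1-one | CC1=CCCC(C)(C)C1=O | starting material
7 | ring B triflate, 2,6,6-trimethylcyclohexa-1,3-dien-1-yl triflate | CC1=C(OS(=O)(=O)C(F)(F)F)C(C)(C)CC=C1 | intermediate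
8 | (E)-3-methylpent-2-en-4-yn-1-ol | C#C/C(C)=C/CO | starting material
9 | (E)-3-methylpent-2-en-4-ynal | C#C/C(C)=C/C=O | intermediate
10 | 3-bromo-1-(trimethylsilyl)prop-1-yne | C[Si](C)(C)C#CCBr | starting material
11 | diethyl [3-(trimethylsilyl)prop-2-yn-1-yl]phosphonate | CCOP(=O)(CC#C[Si](C)(C)C)OCC | intermediate
12 | trimethyl[(3E,5E)-6-methylocta-3,5-diene-1,7-diyn-1-yl]silane (chain module) | C#C/C(C)=C/C=C/C#C[Si](C)(C)C | intermediate
13 | C14-silylated dienediyne A (ring A–C≡C–C(Me)=CH–CH=CH–C≡C–TMS, 3R, 9E,11E) | C[Si](C)(C)C#C/C=C/C=C(\C)C#CC1=C(C)C[C@@H](O[Si](C)(C)C(C)(C)C)CC1(C)C | intermediate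
14 | C18 alkyne A (3R, 9E,11E, terminal alkyne C13≡C14) | C#C/C=C/C=C(\C)C#CC1=C(C)C[C@@H](O[Si](C)(C)C(C)(C)C)CC1(C)C | intermediate
15 | C14'-silylated dienediyne B (ring B–C≡C–C(Me)=CH–CH=CH–C≡C–TMS, 9'E,11'E) | CC1=C(C#C/C(C)=C/C=C/C#C[Si](C)(C)C)C(C)(C)CC=C1 | intermediate
16 | C18 alkyne B (9'E,11'E, terminal alkyne C13'≡C14') | CC1=C(C#C/C(C)=C/C=C/C#C)C(C)(C)CC=C1 | intermediate
17 | acetylene | C#C | starting material
18 | (E)-1-bromo-2-iodoethene | Br/C=C/I | intermediate
19 | alkenylalane B, dimethyl[(1E,3E,5E)-2,6-dimethyl-8-(2,6,6-trimethylcyclohexa-1,3-dien-1-yl)octa-1,3,5-trien-7-yn-1-yl]alane | CC1=C(C#C/C(C)=C/C=C/C(C)=C/[Al](C)C)C(C)(C)CC=C1 | intermediate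
20 | bromopolyene B, 1-[(3E,5E,7E,9E)-10-bromo-3,7-dimethyldeca-3,5,7,9-tetraen-1-yn-1-yl]-2,6,6-trimethylcyclohexa-1,3-diene | CC1=C(C#C/C(C)=C/C=C/C(C)=C/C=C/Br)C(C)(C)CC=C1 | intermediate
21 | alkenylalane A (Me2Al at C14, 13E, ring A with 3R-OTBS) | C[Al](C)/C=C(C)/C=C/C=C(\C)C#CC1=C(C)C[C@@H](O[Si](C)(C)C(C)(C)C)CC1(C)C | intermediate
22 | (3R)-3-(tert-butyldimethylsilyloxy)-3',4',7,8,7',8'-hexadehydro-β,β-carotene (all-E) | CC1=C(C#C/C(C)=C/C=C/C(C)=C/C=C/C=C(C)/C=C/C=C(\C)C#CC2=C(C)C[C@@H](O[Si](C)(C)C(C)(C)C)CC2(C)C)C(C)(C)CC=C1 | intermediate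
23 | (3R)-all-E-3',4',7,8,7',8'-hexadehydro-β,β-caroten-3-ol | CC1=C(C#C/C(C)=C/C=C/C(C)=C/C=C/C=C(C)/C=C/C=C(\C)C#CC2=C(C)C[C@@H](O)CC2(C)C)C(C)(C)CC=C1 | target

Total step count: 12. Longest linear sequence: 6 (steps 1, 2, 3, 8, 11, 12).

Steps most likely to fail

1. Step 11. The order of the two couplings may be lost. Oxidative addition into the C–Br bond of the first product could begin while the linchpin is still present, or part of an alane could be protonated. In either case the stoichiometry drifts and homodimeric polyenes form. The fallback reverses the polarity and works stepwise; it sets out from 16 and 14 and comes back at 22. Both alkynes are methylaluminated as before, but the alanes 19 and 21 are quenched with iodine to give the isolable C19 vinyl iodide B F1 and C19 vinyl iodide A F3. F1 is Stille-coupled (Pd2(dba)3, AsPh3, NMP, rt) with an excess of commercial (E)-1,2-bis(tributylstannyl)ethene. Here the excess of the cheap C2 reagent, rather than a halogen gap, secures single coupling and gives the C21 trienylstannane B F2. A second Stille coupling of F2 with F3 gives 22.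

2. Step 4. γ-Deprotonation of the hindered enone may be incomplete, or the electron-rich dienyl triflate may decompose on isolation or in step 9. The fallback replaces cross-coupling by carbonyl addition and dehydration; it sets out from 6 and 12 and comes back at 15. The lithium acetylide of 12 (n-BuLi, THF, −78 °C) adds 1,2 to the enone and gives the tertiary dienynol F4. Catalytic p-TsOH in toluene at rt then ionises the allylic, propargylic carbinol. The resulting cation can lose a proton only from C3', so a 1,4-dehydration gives the ring B diene of 15, and the methanolysis stage of step 9 leads on to 16.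

3. Step 8. Oxidative addition and transmetalation at the tetrasubstituted triflate flanked by a quaternary carbon may be slow, so that copper-mediated homocoupling of the alkyne overtakes cross-coupling. The fallback sets out from 4 and 12 and comes back at 13. The lithium acetylide of 12 (with CeCl3 to suppress enolisation) adds to ketone 4 and gives the tertiary propargylic alcohol F5. Dehydration with the Burgess reagent (benzene, 50 °C) can only take the single β-hydrogen at C5, and it does not depend on the relative configuration because the propargylic carbinol ionises readily. This gives the C5=C6 bond of 13, and the methanolysis stage of step 8 leads on to 14.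

Further compounds
F1 | step 11 | C19 vinyl iodide B, 1-[(3E,5E,7E)-8-iodo-3,7-dimethylocta-3,5,7-trien-1-yn-1-yl]-2,6,6-trimethylcyclohexa-1,3-diene | CC1=C(C#C/C(C)=C/C=C/C(C)=C/I)C(C)(C)CC=C1
F2 | step 11 | C21 trienylstannane B, tributyl[(1E,3E,5E,7E)-4,8-dimethyl-10-(2,6,6-trimethylcyclohexa-1,3-dien-1-yl)deca-1,3,5,7-tetraen-9-yn-1-yl]stannane | CC1=C(C#C/C(C)=C/C=C/C(C)=C/C=C/[Sn](CCCC)(CCCC)CCCC)C(C)(C)CC=C1
F3 | step 11 | C19 vinyl iodide A (iodine at C14, 9E,11E,13E, ring A with 3R-OTBS) | I/C=C(C)/C=C/C=C(\C)C#CC1=C(C)C[C@@H](O[Si](C)(C)C(C)(C)C)CC1(C)C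
F4 | step 4 | tertiary dienynol, 2,6,6-trimethyl-1-[(3E,5E)-3-methyl-8-(trimethylsilyl)octa-3,5-diene-1,7-diyn-1-yl]cyclohex-2-en-1-ol (racemic) | OC1(C#C/C(C)=C/C=C/C#C[Si](C)(C)C)C(C)=CCCC1(C)C
F5 | step 8 | tertiary propargylic alcohol, (4R,6R)-4-(tert-butyldimethylsilyloxy)-2,2,6-trimethyl-1-[(3E,5E)-3-methyl-8-(trimethylsilyl)octa-3,5-diene-1,7-diyn-1-yl]cyclohexan-1-ol (carbinol centre undefined) | OC1(C#C/C(C)=C/C=C/C#C[Si](C)(C)C)[C@H](C)C[C@@H](O[Si](C)(C)C(C)(C)C)CC1(C)C
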